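**Plan**

- Retrosynthesis: the O–CH3 and aryl C–Br bonds are cut first. The secondary methyl carbon C2 is traced to a C2 ketone, and the exocyclic C3=CHBr to α-formylation of that ketone. The ring bond between the quaternary benzylic carbon C1 and the ring CH2 C5 is cut by a retro-1,2-shift to a 1-(1-arylvinyl)cyclobutan-1-ol, which is cut at the vinyl–carbinol bond.
- Enabling feature: C1 is a benzylic ring carbon carrying CH3 and an o-oxygenated, p-methylated aryl ring, and its ring neighbour C2 can sit at the carbinol level. Protonating the =CH2 of the 1,1-disubstituted styrene therefore makes the C1 methyl and a stabilised cation next to a strained cyclobutanol (C2, C3, C4, C5), whose CH2 (C5) shifts to C1.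
- Forward order: the chain is joined by Shapiro reaction and addition to cyclobutanone; the four-membered ring is enlarged to the cyclopentanone; then follow the C3 bromomethylene, the aryl bromide, the C2 methylene and its reduction, and O-demethylation.
- Stereochemistry: C1 comes from the chiral acid in the ring enlargement, the (E)-bromoalkene from thermodynamic control in the β-bromo enone, and C2 from H2 delivery anti to the aryl group.

Key step: step 3

Remark: the antipode of the chiral acid that gives (S)-6 is fixed in a pilot run; the descriptor at the quaternary carbon changes from S (6–9) to R (10–13) only because the CIP priorities change, not the spatial arrangement. Compounds 1 and 3 are taken as commercially available.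

**Step 1**
Reactants: 1 1-(2-methoxy-4-methylphenyl)ethan-1-one
Product: 2 N'-[(1E)-1-(2-methoxy-4-methylphenyl)ethylidene]-2,4,6-tri(propan-2-yl)benzenesulfonohydrazide
Conditions: 2,4,6-triisopropylbenzenesulfonohydrazide, cat. HCl, MeOH, rt
Reagents that add atoms: 2,4,6-triisopropylbenzenesulfonohydrazide, CC(C)c1cc(C(C)C)c(S(=O)(=O)NN)c(C(C)C)c1
Why: Acid-catalysed hydrazone formation gives the substrate for a Shapiro reaction whose only α-hydrogens lie on the methyl group.

**Step 2**
Reactants: 2 N'-[(1E)-1-(2-methoxy-4-methylphenyl)ethylidene]-2,4,6-tri(propan-2-yl)benzenesulfonohydrazide; 3 cyclobutanone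
Product: 5 1-[1-(2-methoxy-4-methylphenyl)ethenyl]cyclobutan-1-ol, via α-arylvinyllithium 4 (not isolated)
Conditions: n-BuLi (2.2 equiv), THF, −78 → 0 °C; then 3, −78 °C → rt; H2O
Reagents that add atoms: none
Why: The Shapiro reaction (double deprotonation, loss of sulfinate and N2) should give the regiodefined vinyllithium, which adds 1,2 to the strain-activated carbonyl of cyclobutanone; no stereocentre is formed.

**Step 3**
Reactants: 5 1-[1-(2-methoxy-4-methylphenyl)ethenyl]cyclobutan-1-ol
Product: 6 (2S)-2-(2-methoxy-4-methylphenyl)-2-methylcyclopentan-1-one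
Conditions: chiral BINOL-derived N-triflylphosphoramide (5 mol %, antipode giving (S)-6), toluene, −40 °C
Reagents that add atoms: none
Why: The chiral acid protonates the terminal CH2 of the 1,1-disubstituted styrene, which completes the C-methyl group and gives a tertiary benzylic cation, stabilised by the o-methoxy/p-methyl aryl ring, as a contact ion pair with the chiral anion hydrogen-bonded to the carbinol OH. One of the two enantiotopic cyclobutane CH2 groups then migrates to the cationic carbon with oxygen lone-pair assistance (protio-semipinacol rearrangement), so the cyclopentane is closed by a [1,2]-carbon shift, a four- to five-membered ring enlargement, and not by an exo or endo attack. Release of roughly 20 kcal/mol of cyclobutane strain and formation of the C=O bond should make the shift fast and irreversible. The closest known reaction type is the chiral Brønsted acid- or hydrogen-bond-donor/HCl-catalysed protio-semipinacol ring expansion of tertiary vinylic cycloalkanols, and the racemic acid-promoted version is classical for 1-(1-arylvinyl)cyclobutanols. The single new stereocentre, the quaternary benzylic carbon, is set by the catalyst, which selects the cation face and thereby which enantiotopic CH2 migrates. The step needs Markovnikov protonation in preference to ionisation of the tertiary alcohol and a suppressed racemic background; the donor aryl group, the absence of any other migrating group on the carbinol carbon, the non-polar solvent and the low temperature should secure this.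

**Step 4**
Reactants: 6 (2S)-2-(2-methoxy-4-methylphenyl)-2-methylcyclopentan-1-one
Product: 7 (2S,5Z)-5-(hydroxymethylidene)-2-(2-methoxy-4-methylphenyl)-2-methylcyclopentan-1-one
Conditions: NaH, HCO2Et, cat. EtOH, THF, 0 °C → rt; 1 M HCl work-up
Reagents that add atoms: ethyl formate, CCOC=O
Why: Crossed Claisen condensation (α-formylation) can occur only at C5 because C2 is quaternary, and the product should exist as the hydrogen-bonded (Z)-hydroxymethylene tautomer.

**Step 5**
Reactants: 7 (2S,5Z)-5-(hydroxymethylidene)-2-(2-methoxy-4-methylphenyl)-2-methylcyclopentan-1-one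
Product: 8 (2S,5E)-5-(bromomethylidene)-2-(2-methoxy-4-methylphenyl)-2-methylcyclopentan-1-one
Conditions: (COBr)2, DMF (cat.), CH2Cl2, 0 °C → rt
Reagents that add atoms: oxalyl bromide, O=C(Br)C(=O)Br
Why: Vilsmeier-type activation of the vinylogous acid and bromide addition–elimination give the β-bromo enone, which should equilibrate under the HBr formed to the more stable (E) isomer, with Br anti to the carbonyl and cis to the ring CH2 as in the target.

**Step 6**
Reactants: 8 (2S,5E)-5-(bromomethylidene)-2-(2-methoxy-4-methylphenyl)-2-methylcyclopentan-1-one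
Product: 9 (2S,5E)-5-(bromomethylidene)-2-(5-bromo-2-methoxy-4-methylphenyl)-2-methylcyclopentan-1-one
Conditions: NBS, MeCN, 0 °C → rt, dark
Reagents that add atoms: N-bromosuccinimide, O=C1CCC(=O)N1Br
Why: Electrophilic aromatic bromination should go para to the methoxy group (ortho to the methyl), the most activated open position, while the enone is electron-poor and has no enolisable α-hydrogen.

**Step 7**
Reactants: 9 (2S,5E)-5-(bromomethylidene)-2-(5-bromo-2-methoxy-4-methylphenyl)-2-methylcyclopentan-1-one
Product: 10 1-bromo-5-[(1R,3E)-3-(bromomethylidene)-1-methyl-2-methylidenecyclopentyl]-4-methoxy-2-methylbenzene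
Conditions: Tebbe reagent, pyridine (cat.), THF/toluene, −40 °C → rt
Reagents that add atoms: Tebbe reagent, C[Al](C)C[Ti](Cl)(C1C=CC=C1)C1C=CC=C1
Why: Tebbe methylenation through the titanium methylidene is non-basic, works on hindered ketones and leaves vinyl and aryl bromides untouched.

**Step 8**
Reactants: 10 1-bromo-5-[(1R,3E)-3-(bromomethylidene)-1-methyl-2-methylidenecyclopentyl]-4-methoxy-2-methylbenzene
Product: 11 1-bromo-5-[(1R,2R,3E)-3-(bromomethylidene)-1,2-dimethylcyclopentyl]-4-methoxy-2-methylbenzene
Conditions: 2-nitrobenzenesulfonohydrazide (excess), Et3N, CH2Cl2, rt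
Reagents that add atoms: none
Why: Diimide reduction transfers H2 syn and concertedly, prefers the 1,1-disubstituted alkene over the trisubstituted bromoalkene and cannot cleave C–Br bonds; hydrogen should reach the ring carbon on the face opposite the bulky o-substituted aryl group of the neighbouring quaternary centre, which places the new methyl cis to the aryl group (2R).

**Step 9**
Reactants: 11 1-bromo-5-[(1R,2R,3E)-3-(bromomethylidene)-1,2-dimethylcyclopentyl]-4-methoxy-2-methylbenzene
Product: 13 4-bromo-2-[(1R,2R,3E)-3-(bromomethylidene)-1,2-dimethylcyclopentyl]-5-methylphenol, via aryloxydibromoborane 12 (not isolated)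
Conditions: BBr3, CH2Cl2, −78 → 0 °C; then H2O, 0 °C
Reagents that add atoms: none
Why: Lewis acid cleavage of the aryl methyl ether (BBr3 demethylation) through the aryloxydibromoborane, hydrolysed cold, should leave both C–Br bonds, the alkene geometry and the stereocentres unchanged.

**Compound list**

1 | 1-(2-methoxy-4-methylphenyl)ethan-1-one | COc1cc(C)ccc1C(C)=O | starting material
2 | N'-[(1E)-1-(2-methoxy-4-methylphenyl)ethylidene]-2,4,6-tri(propan-2-yl)benzenesulfonohydrazide | COc1cc(C)ccc1/C(C)=N/NS(=O)(=O)c1c(C(C)C)cc(C(C)C)cc1C(C)C | intermediate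
3 | cyclobutanone | O=C1CCC1 | starting material
4 | [1-(2-methoxy-4-methylphenyl)ethenyl]lithium (formed in situ) | [Li]C(=C)c1ccc(C)cc1OC | intermediate
5 | 1-[1-(2-methoxy-4-methylphenyl)ethenyl]cyclobutan-1-ol | COc1cc(C)ccc1C(=C)C1(O)CCC1 | intermediate
6 | (2S)-2-(2-methoxy-4-methylphenyl)-2-methylcyclopentan-1-one | COc1cc(C)ccc1[C@]1(C)CCCC1=O | intermediate
7 | (2S,5Z)-5-(hydroxymethylidene)-2-(2-methoxy-4-methylphenyl)-2-methylcyclopentan-1-one | COc1cc(C)ccc1[C@]1(C)CC/C(=C/O)C1=O | intermediate
8 | (2S,5E)-5-(bromomethylidene)-2-(2-methoxy-4-methylphenyl)-2-methylcyclopentan-1-one | COc1cc(C)ccc1[C@]1(C)CC/C(=C\Br)C1=O | intermediate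
9 | (2S,5E)-5-(bromomethylidene)-2-(5-bromo-2-methoxy-4-methylphenyl)-2-methylcyclopentan-1-one | COc1cc(C)c(Br)cc1[C@]1(C)CC/C(=C\Br)C1=O | intermediate
10 | 1-bromo-5-[(1R,3E)-3-(bromomethylidene)-1-methyl-2-methylidenecyclopentyl]-4-methoxy-2-methylbenzene | COc1cc(C)c(Br)cc1[C@]1(C)CC/C(=C\Br)C1=C | intermediate
11 | 1-bromo-5-[(1R,2R,3E)-3-(bromomethylidene)-1,2-dimethylcyclopentyl]-4-methoxy-2-methylbenzene | COc1cc(C)c(Br)cc1[C@]1(C)CC/C(=C\Br)[C@@H]1C | intermediate
12 | {4-bromo-2-[(1R,2R,3E)-3-(bromomethylidene)-1,2-dimethylcyclopentyl]-5-methylphenoxy}dibromoborane (formed in situ) | Cc1cc(OB(Br)Br)c([C@]2(C)CC/C(=C\Br)[C@@H]2C)cc1Br | intermediate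
13 | 4-bromo-2-[(1R,2R,3E)-3-(bromomethylidene)-1,2-dimethylcyclopentyl]-5-methylphenol | Cc1cc(O)c([C@]2(C)CC/C(=C\Br)[C@@H]2C)cc1Br | target

Total step count: 9. Longest linear sequence: 9 steps (1 → 13).

**Steps most likely to fail**

Step 3. The chiral ion pair may discriminate poorly between the two cation faces, or a non-selective background ionisation may compete, so that 6 would form with low enantiomeric purity. The fallback sets out from 5 and replaces asymmetric catalysis by resolution. Treatment of 5 with catalytic TsOH in toluene should give racemic 2-(2-methoxy-4-methylphenyl)-2-methylcyclopentan-1-one F1. Addition of the lithium derivative of (S)-N,S-dimethyl-S-phenylsulfoximine (n-BuLi, THF, −78 °C) should give two separable β-hydroxy sulfoximines: the adduct of the (S)-ketone, (2S)-2-(2-methoxy-4-methylphenyl)-2-methyl-1-{[(S)-N-methyl-S-phenylsulfonimidoyl]methyl}cyclopentan-1-ol F2, and the adduct of the (R)-ketone, the (2R) diastereomer F3 (carbinol centre as formed in each). After chromatographic separation, thermolysis of F2 in refluxing toluene should return the route at 6.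

Step 8. Hydrogen may be delivered to the face syn to the aryl group, which would give the C2 epimer, or the reduction may stall at the hindered alkene. The fallback sets out from 10 and splits the operation into a hydroboration with a bulky borane and a protonolysis. 9-BBN (THF, 0 °C → rt) should add to the methylidene group with boron on the terminal carbon and hydrogen on the ring carbon anti to the aryl group, giving 9-{[(1R,2R,5E)-5-(bromomethylidene)-2-(5-bromo-2-methoxy-4-methylphenyl)-2-methylcyclopentyl]methyl}-9-borabicyclo[3.3.1]nonane F4. Protonolysis of the primary C–B bond with acetic acid at 100 °C should return the route at 11.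

Step 9. During demethylation the liberated phenol or HBr may add across the exocyclic bromoalkene under the acidic conditions. The fallback sets out from 9 and moves the demethylation to a stage with no acid-labile alkene, then carries a fluoride-labile group.
- BBr3 (CH2Cl2, −78 → 0 °C) on 9 should give (2S,5E)-5-(bromomethylidene)-2-(5-bromo-2-hydroxy-4-methylphenyl)-2-methylcyclopentan-1-one F5.
- TBSCl and imidazole in DMF should give (2S,5E)-5-(bromomethylidene)-2-{5-bromo-2-[(tert-butyldimethylsilyl)oxy]-4-methylphenyl}-2-methylcyclopentan-1-one F6.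
- Tebbe methylenation should give {4-bromo-2-[(1R,3E)-3-(bromomethylidene)-1-methyl-2-methylidenecyclopentyl]-5-methylphenoxy}(tert-butyl)dimethylsilane F7.
- Diimide reduction should give {4-bromo-2-[(1R,2R,3E)-3-(bromomethylidene)-1,2-dimethylcyclopentyl]-5-methylphenoxy}(tert-butyl)dimethylsilane F8.
- TBAF in THF at 0 °C should return the route at 13.

**Further compounds**

F1 | step 3 | rac-2-(2-methoxy-4-methylphenyl)-2-methylcyclopentan-1-one | COc1cc(C)ccc1C1(C)CCCC1=O
F2 | step 3 | (2S)-2-(2-methoxy-4-methylphenyl)-2-methyl-1-{[(S)-N-methyl-S-phenylsulfonimidoyl]methyl}cyclopentan-1-ol | COc1cc(C)ccc1[C@]1(C)CCCC1(O)C[S@@](=O)(=NC)c1ccccc1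
F3 | step 3 | (2R)-2-(2-methoxy-4-methylphenyl)-2-methyl-1-{[(S)-N-methyl-S-phenylsulfonimidoyl]methyl}cyclopentan-1-ol | COc1cc(C)ccc1[C@@]1(C)CCCC1(O)C[S@@](=O)(=NC)c1ccccc1
F4 | step 8 | 9-{[(1R,2R,5E)-5-(bromomethylidene)-2-(5-bromo-2-methoxy-4-methylphenyl)-2-methylcyclopentyl]methyl}-9-borabicyclo[3.3.1]nonane | COc1cc(C)c(Br)cc1[C@]1(C)CC/C(=C\Br)[C@@H]1CB1C2CCCC1CCC2
F5 | step 9 | (2S,5E)-5-(bromomethylidene)-2-(5-bromo-2-hydroxy-4-methylphenyl)-2-methylcyclopentan-1-one | Cc1cc(O)c([C@]2(C)CC/C(=C\Br)C2=O)cc1Br
F6 | step 9 | (2S,5E)-5-(bromomethylidene)-2-{5-bromo-2-[(tert-butyldimethylsilyl)oxy]-4-methylphenyl}-2-methylcyclopentan-1-one | Cc1cc(O[Si](C)(C)C(C)(C)C)c([C@]2(C)CC/C(=C\Br)C2=O)cc1Br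
F7 | step 9 | {4-bromo-2-[(1R,3E)-3-(bromomethylidene)-1-methyl-2-methylidenecyclopentyl]-5-methylphenoxy}(tert-butyl)dimethylsilane | Cc1cc(O[Si](C)(C)C(C)(C)C)c([C@]2(C)CC/C(=C\Br)C2=C)cc1Br
F8 | step 9 | {4-bromo-2-[(1R,2R,3E)-3-(bromomethylidene)-1,2-dimethylcyclopentyl]-5-methylphenoxy}(tert-butyl)dimethylsilane | Cc1cc(O[Si](C)(C)C(C)(C)C)c([C@]2(C)CC/C(=C\Br)[C@@H]2C)cc1Br
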